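12.8 % of the free monomer charged stayed free in the larch run and 60.5 % in the maple run, each a mean of readings that wander within their scatter.

| flask | free monomer | transfer agent | protic impurity | initiator | stray impurity | remark | time |
|---|---|---|---|---|---|---|---|
| larch | 0.80 M | 0.012 M | 0.016 M | 0.46 mol% | 4 mM | run made earlier |  |
| maple | 0.80 M | 0.048 M | 0.016 M | 0.46 mol% | 4 mM | run made earlier |  |
| flask | 0.80 M | 0.0240 M | 0.0160 M | 0.46 mol% | 4.0 mM |  | 3.0 h |

| run | time / h | monomer in chains / % | free monomer / % |
|---|---|---|---|
| larch | 0.417 | 84 | 15 |
| larch | 0.833 | 85 | 13 |
| larch | 1.33 | 85 | 12 |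
| larch | 1.50 | 87 | 12 |
| larch | 2.00 | 84 | 11 |
| larch | 2.50 | 87 | 14 |
| maple | 0.417 | 37 | 61 |
| maple | 0.833 | 35 | 62 |
| maple | 1.33 | 38 | 58 |
| maple | 1.50 | 37 | 60 |
| maple | 2.00 | 39 | 61 |
| maple | 2.50 | 38 | 61 |

(scatter of a reading: 1.5 percentage points)

- the average divides the monomer in chains by the number of chains begun, living and dead together
- the earlier runs do not show the number of chains; that part of a forecast is a guess

- average number of monomer units in a chain (chains begun, living or dead) at 3.0 h
- part of the free monomer that has reacted at 3.0 h

Did the larch run stop for want of monomer? No: at 2.50 h its free monomer still reads near that mean, and it already read near there at 0.417 h. Growth stopped early with monomer left, a stall called dead-end polymerisation.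

What differs between the two runs? The charge of [transfer agent], by a factor of 4.00; their other charges are equal.

And the stall? Take the logarithm of charged over final free monomer. The larch run gives 2.05, the maple run 0.503, a ratio of 4.08.

So what do you carry? The stopping product, charged [transfer agent] times that logarithm. It reads 0.0246 M in the larch run and 0.0241 M in the maple run; their mean is 0.0244 M.

Two runs make any line, don't they? They do. But this flask lies between them in [transfer agent], with its other charges the same.

Then this flask? My reckoning: at 0.0240 M the logarithm is 1.02, so c is 63.8 %. For dp I have no number, since the runs show no chains.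

The forecast says c 63 % and dp 70, remarking: “The runs don't show chain numbers, so dp is a guess”.

The simulation gives this flask c 63.7 % and dp 172, which is 2.46 times the forecast's dp.

    living end + transfer agent → dead chain (kL = 0.180 M⁻¹ s⁻¹)
    protic impurity + free monomer → quenched substrate (k = 0.340 M⁻¹ s⁻¹)
    free monomer + living end → monomer in chains + living end, rate k3*[living end]*[free monomer] (k = 1.40 M⁻¹ s⁻¹)
    initiator + stray impurity → spent initiator (k = 25.0 M⁻¹ s⁻¹)
    free monomer + initiator → living end + monomer in chains (k = 0.400 M⁻¹ s⁻¹)

In this flask, dp divides monomer in chains by chains begun, and at 3.00 h those stand as 0.00287 M of dead chain, less than the 3.68 mM of initiator charged. The rest stands as 8.13 × 10⁻⁴ M of spent initiator. With [initiator] held at its charged level instead of falling, dp comes to 19.0, so the falling level of initiator is part of why the chains of this flask are so long. For the neighbour charged with 0.060 M of transfer agent, the stopping product gives a logarithm of 0.406, so c 33.4 %; computed, c is 33.3 %.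

Readings and results were computed on assumed constants, noise included.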